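(The rate constants are made up; what happens was integrated by code.)

The free catalyst in these flasks goes round a cycle, and I asked how many rounds a charge of it gets through in the run.

all flasks: substrate 0.081 M; partner 0.146 M; free catalyst 0.81 mM; time 3.0 min

|  | scavenger |
|---|---|
| north-west | 0.0650 M |
| south | 0.0840 M |
| east | 0.110 M |

    scavenger + released group → scavenged by-product (k1 = 3.19 M⁻¹ s⁻¹)
    catalyst intermediate C → free catalyst + product (k2 = 2.59 s⁻¹)
    substrate + catalyst intermediate B → catalyst intermediate C (k3 = 26.7 M⁻¹ s⁻¹)
    partner + released group ⇌ idle adduct, settled at all times (K4 = 13.3 M⁻¹)
    partner + free catalyst → catalyst intermediate A (k5 = 140 M⁻¹ s⁻¹)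
    catalyst intermediate A → released group + catalyst intermediate B (k6 = 2.34 s⁻¹)

1. part of the substrate that has reacted at the end, north-west
2. part of the substrate that has reacted at the end, south
3. part of the substrate that has reacted at the end, east
4. what raising the concentration of scavenger from its lowest to its highest value here does to the part of the substrate that has reacted (changes below 5 percentage points count as none) (it rises / no change / it falls)

- released group is meant together with its idle adduct
- run time (north-west): 3.0 min

Each round turns one substrate into product, and the substrate, charged below the partner, is the limiting reagent. So I first took the dose, catalyst charge times run time, 0.146 M·s. But a round has a price. While substrate is plentiful, it costs mainly the fixed round time T, the time of one round apart from the wait for substrate, 0.862 s, summed from the inverses of 2.34 s⁻¹, 2.59 s⁻¹ and 140 M⁻¹ s⁻¹ times the charged partner, against a wait of 0.462 s at the charged substrate. As substrate S runs low, the wait, the inverse of 26.7 M⁻¹ s⁻¹ times S, grows past T once S is under 0.0434 M, and the rate tends to pseudo-first-order in S. Joining both ends and summing over the run, I set the dose equal to a bill: T times the substrate used, plus ln(charge/left) over 26.7 M⁻¹ s⁻¹. Charging all the substrate to T left 13.2%, and feeding the used amount back gave 10.3%, then 10.9%, so I reckoned 89.1% reacted. The partner wait, 0.0489 s, is the part of T that holds the free partner, 5.67% of it, and the scavenger reaches the bill through the free partner, so I expected one figure for the three flasks.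

The forecast gave 88%, 89% and 89.5%, lower than mine in north-west, and "no change", on this ground: “Even the lowest scavenger level keeps the released group low enough that only a few mM of partner is tied up”.

The flasks gave 88.8%, 88.8% and 88.8%, a change of 0.036 percentage points, so no change. At the reading for north-west, the bill came to 98.7% of the dose. The neighbour of north-west, charged with 4.9 × 10⁻⁴ M of free catalyst, all else held, had a smaller dose, 0.0882 M·s, and reached 66.5%, with 34% of its substrate left. With the same T, its bill at that reading came to 99.0% of its dose.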